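**Retrosynthetic overview** (ring locants O1–O2–C3–C4=C5–C6; side chain C1′–C8′)
1. Target 26 ⇐ ethyl ester 25 ⇐ anti-dehydration (C4–H/C5–OH) of 1,2-dioxan-5-ol 24; the 1,2-dioxane is the only ring and is closed in step 8.
2. 24 ⇐ epoxy enoate 22: invertive perhydrolysis of a Shi epoxide at C6 (sets C6), then 6-exo peroxy-Michael closure steered by a sacrificial C4 centre (sets C3).
3. 22 ⇐ skipped dienoate 21 ⇐ allylic boronic ester 16 by a Zweifel-type 1,2-boronate shift onto a β-acrylate unit (C3–C4 bond; new).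
4. 16 ⇐ alkenyl boronic ester 11 + lithiated propyl carbamate: lithiation–borylation, whose 1,2-metallate shift forges C4–C5 and sets C4.
5. 11 ⇐ hex-1-ene by two ZACA carboaluminations (C4′, C2′) and Negishi coupling with bromoalkenyl boronate 8, which fixes the C5=C6 geometry.

Assumption: the face selectivities of (+)-(NMI)2ZrCl2, (+)-sparteine and the D-fructose-derived Shi ketone follow the published empirical models; if a model points the other way, the antipodal catalyst or ligand is used.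

**Step 1**
Reactants: 1 hex-1-ene; 2 triethylaluminium; 3 vinyl bromide
Product: 5 (4S)-4-ethyloct-1-ene, via 2-ethylhexylalane 4 (not isolated)
Conditions: Et3Al, (+)-(NMI)2ZrCl2 (5 mol%), IBAO, CH2Cl2, 0 °C → rt; evaporate; Zn(OTf)2, vinyl bromide (excess), PdCl2(DPEphos) (3 mol%), DIBAL-H (6 mol%), DMF, rt
Reagents that add atoms: none
Why: The Negishi ZACA reaction (Zr-catalysed asymmetric carboalumination) adds Et–Al across the terminal alkene under catalyst control to set C4′ (S), and the alkylalane is vinylated in the same pot by Zn-promoted Pd-catalysed Negishi coupling, which does not touch the stereocentre.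

**Step 2**
Reactants: 6 but-1-yne
Product: 8 2-[(1Z)-2-bromobut-1-en-1-yl]-4,4,5,5-tetramethyl-1,3,2-dioxaborolane, via bromoalkenyldibromoborane 7 (not isolated)
Conditions: BBr3, CH2Cl2, −78 → −40 °C; then pinacol, −78 °C → rt
Reagents that add atoms: boron tribromide BrB(Br)Br; pinacol CC(C)(O)C(C)(C)O
Why: syn-Bromoboration of the terminal alkyne (haloboration) puts B on C1 and Br on C2 on the same side, and pinacol esterification at low temperature gives the bench-stable (Z)-bromoalkenyl boronate without Z/E isomerisation.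

**Step 3**
Reactants: 5 (4S)-4-ethyloct-1-ene; 9 trimethylaluminium; 8 2-[(1Z)-2-bromobut-1-en-1-yl]-4,4,5,5-tetramethyl-1,3,2-dioxaborolane
Product: 11 2-[(1Z,4S,6S)-2,6-diethyl-4-methyldec-1-en-1-yl]-4,4,5,5-tetramethyl-1,3,2-dioxaborolane, via alkylalane 10 (not isolated)
Conditions: Me3Al, (+)-(NMI)2ZrCl2 (4 mol%), MAO, CH2Cl2, 0 °C → rt; evaporate; Zn(OTf)2, 8 (3 equiv), PdCl2(DPEphos)/DIBAL-H, DMF, 23–50 °C
Reagents that add atoms: none
Why: A second ZACA reaction (methylalumination, reagent control, about 8:1 dr over the remote C4′ centre, minor epimer removed by chromatography at 24) sets C2′ (S), and Zn/Pd Negishi coupling at the C–Br bond of 8 proceeds with retention of alkene geometry, so the side chain ends up cis to boron (Z), the geometry that later defines C6.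

**Step 4**
Reactants: 12 propan-1-ol
Product: 13 propyl N,N-diisopropylcarbamate
Conditions: i-Pr2NC(O)Cl, Et3N, toluene, reflux
Reagents that add atoms: N,N-diisopropylcarbamoyl chloride CC(C)N(C(C)C)C(Cl)=O
Why: O-Carbamoylation of the primary alcohol installs the Hoppe carbamate that directs α-lithiation and later serves as the leaving group.

**Step 5**
Reactants: 13 propyl N,N-diisopropylcarbamate; 11 2-[(1Z,4S,6S)-2,6-diethyl-4-methyldec-1-en-1-yl]-4,4,5,5-tetramethyl-1,3,2-dioxaborolane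
Product: 16 2-[(3S,4Z,7S,9S)-5,9-diethyl-7-methyltridec-4-en-3-yl]-4,4,5,5-tetramethyl-1,3,2-dioxaborolane, via lithiated carbamate 14 (not isolated), via lithium boronate complex 15 (not isolated)
Conditions: 13, s-BuLi, (+)-sparteine, Et2O, −78 °C, 5 h; add 11, −78 °C; MgBr2·OEt2, −78 → 35 °C
Reagents that add atoms: none
Why: Hoppe–Aggarwal lithiation–borylation: sparteine-mediated enantioselective deprotonation gives the configurationally stable (R)-α-lithio carbamate, which adds to boron with retention, and the alkenyl group then makes a stereospecific 1,2-metallate shift from B to C with inversion (anti to the carbamate), forming the C4–C5 bond and the sacrificial C4 centre (3S in 16) with the alkene geometry unchanged.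

**Step 6**
Reactants: 16 2-[(3S,4Z,7S,9S)-5,9-diethyl-7-methyltridec-4-en-3-yl]-4,4,5,5-tetramethyl-1,3,2-dioxaborolane; 17 ethyl (2Z)-3-iodoprop-2-enoate
Product: 21 ethyl (2E,4R,5Z,8S,10S)-4,6,10-triethyl-8-methyltetradeca-2,5-dienoate, via alkenylmagnesium reagent 18 (not isolated), via magnesium boronate complex 19 (not isolated), via iodoboronate 20 (not isolated)
Conditions: 17, i-PrMgCl·LiCl, THF, −40 °C; add 16, −40 → −20 °C; I2, THF, −78 °C; NaOEt, EtOH, −78 → 0 °C
Reagents that add atoms: none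
Why: Proposed new method: a Zweifel-type coupling with an ester-bearing alkenylmagnesium, in which the LiCl-solvated (Z)-β-magnesioacrylate 18 adds to the boronic ester to give boronate complex 19 (a boron dienolate equivalent), iodination at the ester α-carbon triggers a 1,2-shift of the C4 carbon from boron to C3 with retention at C4 (20), and ethoxide-induced anti-elimination of iodide and the boryl group converts the Z-alkenyl unit into the E-enoate; the closest known reaction type is the Zweifel olefination of secondary boronic esters with vinyl- or alkenyl-lithium and Grignard reagents, not yet shown with an acrylate-type alkenylmetal.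

**Step 7**
Reactants: 21 ethyl (2E,4R,5Z,8S,10S)-4,6,10-triethyl-8-methyltetradeca-2,5-dienoate
Product: 22 ethyl (2E,4R)-4-[(2R,3S)-3-ethyl-3-[(2S,4S)-4-ethyl-2-methyloctyl]oxiran-2-yl]hex-2-enoate
Conditions: Shi ketone (D-fructose-derived, 30 mol%), Oxone, K2CO3, Bu4NHSO4, MeCN/DMM/aq. borate–EDTA buffer (pH 10.5), 0 °C
Reagents that add atoms: potassium peroxymonosulfate (Oxone) [K+].[O-]S(=O)(=O)OO
Why: Shi asymmetric epoxidation (chiral dioxirane, spiro transition state) attacks only the electron-rich trisubstituted alkene, leaves the enoate untouched, and by reagent control gives the (2R,3S)-epoxide, i.e. C5 (R) and C6 (S).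

**Step 8**
Reactants: 22 ethyl (2E,4R)-4-[(2R,3S)-3-ethyl-3-[(2S,4S)-4-ethyl-2-methyloctyl]oxiran-2-yl]hex-2-enoate
Product: 24 ethyl 2-[(3R,4S,5R,6R)-4,6-diethyl-6-[(2S,4S)-4-ethyl-2-methyloctyl]-5-hydroxy-1,2-dioxan-3-yl]acetate, via hydroperoxy alcohol 23 (not isolated)
Conditions: anhyd. H2O2 in Et2O, H3PMo12O40 (5 mol%), 0 °C → rt; then Et2NH, CF3CH2OH, rt
Reagents that add atoms: hydrogen peroxide OO
Why: Molybdenum-catalysed perhydrolysis opens the epoxide at the fully substituted carbon with inversion (anti opening, borderline SN2) to set C6 (R) in 23, and the base-mediated 6-exo peroxy-Michael addition then closes the 1,2-dioxane through a chair in which the new C3 substituent is equatorial and trans to the C4 ethyl group, setting C3 (R).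

**Step 9**
Reactants: 24 ethyl 2-[(3R,4S,5R,6R)-4,6-diethyl-6-[(2S,4S)-4-ethyl-2-methyloctyl]-5-hydroxy-1,2-dioxan-3-yl]acetate
Product: 25 ethyl 2-[(3R,6R)-4,6-diethyl-6-[(2S,4S)-4-ethyl-2-methyloctyl]-3,6-dihydro-1,2-dioxin-3-yl]acetate
Conditions: Martin sulfurane, CH2Cl2, 0 °C → rt
Reagents that add atoms: none
Why: Martin sulfurane dehydration is an anti E2 elimination in which the axial C5 alkoxysulfonium and the axial C4–H are trans-diaxial, and since C6 carries no hydrogen only the ring C4=C5 alkene can form, with C3 and C6 untouched.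

**Step 10**
Reactants: 25 ethyl 2-[(3R,6R)-4,6-diethyl-6-[(2S,4S)-4-ethyl-2-methyloctyl]-3,6-dihydro-1,2-dioxin-3-yl]acetate
Product: 26 2-[(3R,6R)-4,6-diethyl-6-[(2S,4S)-4-ethyl-2-methyloctyl]-3,6-dihydro-1,2-dioxin-3-yl]acetic acid
Conditions: LiOH, THF/H2O (3:1), 0 °C; then 1 M HCl to pH 3
Reagents that add atoms: lithium hydroxide [Li+].[OH-]
Why: Cold saponification (acyl substitution) cleaves the ethyl ester under conditions too mild for C2 enolisation/retro-Michael opening or Kornblum–DeLaMare cleavage, so C3 and C6 are preserved.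

**Compound list**
1 | hex-1-ene | C=CCCCC | starting material
2 | triethylaluminium | CC[Al](CC)CC | starting material
3 | vinyl bromide | C=CBr | starting material
4 | diethyl[(2S)-2-ethylhexyl]alumane | CCCC[C@H](CC)C[Al](CC)CC | intermediate
5 | (4S)-4-ethyloct-1-ene | CCCC[C@H](CC)CC=C | intermediate
6 | but-1-yne | CCC#C | starting material
7 | dibromo[(1Z)-2-bromobut-1-en-1-yl]borane | Br/C(CC)=C\B(Br)Br | intermediate
8 | 2-[(1Z)-2-bromobut-1-en-1-yl]-4,4,5,5-tetramethyl-1,3,2-dioxaborolane | Br/C(CC)=C\B1OC(C)(C)C(C)(C)O1 | intermediate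
9 | trimethylaluminium | C[Al](C)C | starting material
10 | [(2S,4S)-4-ethyl-2-methyloctyl]dimethylalumane | CCCC[C@H](CC)C[C@H](C)C[Al](C)C | intermediate
11 | 2-[(1Z,4S,6S)-2,6-diethyl-4-methyldec-1-en-1-yl]-4,4,5,5-tetramethyl-1,3,2-dioxaborolane | CCCC[C@H](CC)C[C@H](C)C/C(CC)=C\B1OC(C)(C)C(C)(C)O1 | intermediate
12 | propan-1-ol | CCCO | starting material
13 | propyl N,N-diisopropylcarbamate | CCCOC(=O)N(C(C)C)C(C)C | intermediate
14 | (1R)-1-lithiopropyl N,N-diisopropylcarbamate (sparteine complex) | CC[C@@H]([Li])OC(=O)N(C(C)C)C(C)C | intermediate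
15 | lithium boronate complex of 11 with the (1R)-1-(carbamoyloxy)propyl group on boron | CCCC[C@H](CC)C[C@H](C)C/C(CC)=C\[B-]1(OC(C)(C)C(C)(C)O1)[C@H](CC)OC(=O)N(C(C)C)C(C)C.[Li+] | intermediate
16 | 2-[(3S,4Z,7S,9S)-5,9-diethyl-7-methyltridec-4-en-3-yl]-4,4,5,5-tetramethyl-1,3,2-dioxaborolane | CCCC[C@H](CC)C[C@H](C)C/C(CC)=C\[C@H](CC)B1OC(C)(C)C(C)(C)O1 | intermediate
17 | ethyl (2Z)-3-iodoprop-2-enoate | CCOC(=O)/C=C\I | starting material
18 | ethyl (2Z)-3-(chloromagnesio)prop-2-enoate | CCOC(=O)/C=C\[Mg]Cl | intermediate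
19 | chloromagnesium boronate complex of 16 with the (Z)-2-(ethoxycarbonyl)vinyl group on boron | CCCC[C@H](CC)C[C@H](C)C/C(CC)=C\[C@H](CC)[B-]1(OC(C)(C)C(C)(C)O1)/C=C\C(=O)OCC.Cl[Mg+] | intermediate
20 | ethyl (4R,5Z,8S,10S)-4,6,10-triethyl-2-iodo-8-methyl-3-(4,4,5,5-tetramethyl-1,3,2-dioxaborolan-2-yl)tetradec-5-enoate (2,3-anti adduct, both C2/C3 pairs) | CCCC[C@H](CC)C[C@H](C)C/C(CC)=C\[C@H](CC)C(B1OC(C)(C)C(C)(C)O1)C(I)C(=O)OCC | intermediate
21 | ethyl (2E,4R,5Z,8S,10S)-4,6,10-triethyl-8-methyltetradeca-2,5-dienoate | CCCC[C@H](CC)C[C@H](C)C/C(CC)=C\[C@H](CC)/C=C/C(=O)OCC | intermediate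
22 | ethyl (2E,4R)-4-[(2R,3S)-3-ethyl-3-[(2S,4S)-4-ethyl-2-methyloctyl]oxiran-2-yl]hex-2-enoate | CCCC[C@H](CC)C[C@H](C)C[C@]1(CC)O[C@@H]1[C@H](CC)/C=C/C(=O)OCC | intermediate
23 | ethyl (2E,4R,5R,6R,8S,10S)-4,6,10-triethyl-6-hydroperoxy-5-hydroxy-8-methyltetradec-2-enoate | CCCC[C@H](CC)C[C@H](C)C[C@@](CC)(OO)[C@H](O)[C@H](CC)/C=C/C(=O)OCC | intermediate
24 | ethyl 2-[(3R,4S,5R,6R)-4,6-diethyl-6-[(2S,4S)-4-ethyl-2-methyloctyl]-5-hydroxy-1,2-dioxan-3-yl]acetate | CCCC[C@H](CC)C[C@H](C)C[C@@]1(CC)OO[C@H](CC(=O)OCC)[C@@H](CC)[C@H]1O | intermediate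
25 | ethyl 2-[(3R,6R)-4,6-diethyl-6-[(2S,4S)-4-ethyl-2-methyloctyl]-3,6-dihydro-1,2-dioxin-3-yl]acetate | CCCC[C@H](CC)C[C@H](C)C[C@]1(CC)C=C(CC)[C@@H](CC(=O)OCC)OO1 | intermediate
26 | 2-[(3R,6R)-4,6-diethyl-6-[(2S,4S)-4-ethyl-2-methyloctyl]-3,6-dihydro-1,2-dioxin-3-yl]acetic acid | CCCC[C@H](CC)C[C@H](C)C[C@]1(CC)C=C(CC)[C@@H](CC(=O)O)OO1 | target

Stereocentre ledger: C4′ (S) in step 1; C2′ (S) in step 3; C6 (R) from the Z-alkene of step 3, the epoxide face of step 7 and the inversion of step 8; C3 (R) in step 8, relayed from C4 (step 5); C4 and C5 are erased in step 9.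

**Total step count:** 10. **Longest linear sequence:** 8 (steps 1, 3, 5, 6, 7, 8, 9, 10).

**Three steps most likely to fail**

Step 6 (the new step). The ester-bearing Grignard may not form the boronate complex below its decomposition temperature, iodine may attack the allyl unit at C6 instead, or ethoxide may move the skipped diene into conjugation. The fallback uses known chemistry and sets out from 16: Matteson homologation with (dichloromethyl)lithium (CH2Cl2, n-BuLi, THF, −100 °C; ZnCl2, → rt), a 1,2-boronate shift with retention at C4, gives 2-[(2S,3Z,6S,8S)-1-chloro-2,4,8-triethyl-6-methyldodec-3-en-1-yl]-4,4,5,5-tetramethyl-1,3,2-dioxaborolane F1. Buffered oxidation (NaBO3·4H2O, THF/H2O, 0 °C) gives (2S,3Z,6S,8S)-2,4,8-triethyl-6-methyldodec-3-enal F2, which is olefinated at once (triethyl phosphonoacetate, LiCl, DBU, MeCN, 0 °C; Horner–Wadsworth–Emmons) and returns to the route at 21.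

Step 8. Perhydrolysis at the fully substituted carbon may erode C6 or trigger Hock cleavage, and the amine-mediated Michael closure may give poor 3,4-trans selectivity. The fallback sets out from 22: perhydrolysis is stopped at the hydroperoxy alcohol 23, which is isolated, and the ring is closed by electrophile-induced cycloperoxymercuration (Hg(OAc)2, cat. HClO4, CH2Cl2, 0 °C; kinetic chair closure) to ethyl 2-(acetoxymercurio)-2-[(3S,4S,5R,6R)-4,6-diethyl-6-[(2S,4S)-4-ethyl-2-methyloctyl]-5-hydroxy-1,2-dioxan-3-yl]acetate F3. Alkaline NaBH4 (0 °C) then replaces mercury by hydrogen and returns to the route at 24.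

Step 9. The sulfurane may give substitution, or the alkoxysulfonium may be displaced by the neighbouring peroxide oxygen (ring contraction). The fallback sets out from 24: mesylation (MsCl, Et3N, CH2Cl2, −20 °C) gives ethyl 2-[(3R,4R,5R,6R)-4,6-diethyl-6-[(2S,4S)-4-ethyl-2-methyloctyl]-5-(methanesulfonyloxy)-1,2-dioxan-3-yl]acetate F4, and base-induced E2 (DBU, toluene, 50 °C) through the same trans-diaxial H4/O5 arrangement returns to the route at 25.

**Further compounds**
F1 | step 6 | 2-[(2S,3Z,6S,8S)-1-chloro-2,4,8-triethyl-6-methyldodec-3-en-1-yl]-4,4,5,5-tetramethyl-1,3,2-dioxaborolane (C1 epimers) | CCCC[C@H](CC)C[C@H](C)C/C(CC)=C\[C@H](CC)C(Cl)B1OC(C)(C)C(C)(C)O1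
F2 | step 6 | (2S,3Z,6S,8S)-2,4,8-triethyl-6-methyldodec-3-enal | CCCC[C@H](CC)C[C@H](C)C/C(CC)=C\[C@H](CC)C=O
F3 | step 8 | ethyl 2-(acetoxymercurio)-2-[(3S,4S,5R,6R)-4,6-diethyl-6-[(2S,4S)-4-ethyl-2-methyloctyl]-5-hydroxy-1,2-dioxan-3-yl]acetate (C2 epimers) | CCCC[C@H](CC)C[C@H](C)C[C@@]1(CC)OO[C@H](C([Hg]OC(C)=O)C(=O)OCC)[C@@H](CC)[C@H]1O
F4 | step 9 | ethyl 2-[(3R,4R,5R,6R)-4,6-diethyl-6-[(2S,4S)-4-ethyl-2-methyloctyl]-5-(methanesulfonyloxy)-1,2-dioxan-3-yl]acetate | CCCC[C@H](CC)C[C@H](C)C[C@@]1(CC)OO[C@H](CC(=O)OCC)[C@@H](CC)[C@H]1OS(C)(=O)=O
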